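**Remarks on the chemistry**

- Locants are those of the cembrane skeleton of the target: C1–C14 ring, C15 lactone α-carbon, C16 lactone carbonyl, C17 exocyclic methylene.
- Structure check: 23 is (1R,3S,4R,13S,14R,7E,11E). The oxygens on C13/C14 are anti, those on C3/C4 are anti, and the lactone is trans-fused. Compounds 14 and 17 have the same spatial arrangement as 23 at every centre they share with it.
- Design changes to the photoprecursor: both hydroxyls are TBS ethers (one silylation step, stable to the acid of the key step). Acetone is rejected as sensitiser because its triplet would also isomerise the two trisubstituted olefins. The C4 carbinol is set by asymmetric epoxidation, not by asymmetric alkynylation of a methyl ketone.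
- The enol ether geometry of 14 is without consequence (C15 ends as CH2); the E isomer is drawn.
- Assumption: (R)-TRIP exposes the Re face of enal 6, as it does for aryl aldehydes; if the sense were opposite, the (S)-acid would be used.
- Assumption: 7 is treated as purchasable (otherwise one step from propargyl alcohol and 4-methoxybenzyl chloride).

## Structural features

Crassocolide B is a cembranolide: a 14-membered carbocycle (C1–C14) with two E-trisubstituted olefins (C7=C8, C11=C12) and an α-methylene-γ-lactone (O–C14, C1, C15, C16, exocyclic C17) fused across C1–C14. The five stereocentres form two clusters. The contiguous triad is C13 (S, acetate), C14 (R, lactone oxygen) and C1 (R), with the two oxygens anti and the lactone trans-fused. The pair is C3 (S, acetate) and C4 (R, tertiary alcohol with methyl), again anti; only the C2 methylene and the ring connect the clusters. Fragile groups are the methylene lactone (Michael acceptor), the allylic C13 acetate, the 1,5-diene geometry (sensitive to acid and to triplet sensitisers), and the lactone itself, which can migrate to the C13 or C3 oxygen once these are free. The real difficulty is closing the 14-membered ring while fixing C1 relative to C14 and leaving both olefins E; the other centres can be set by reagent control in open chains. The key step exploits the array O–C14–C1(–C15–C16)–C2–C3(–O). Read backwards, the lactone oxygen on C14 and the oxygen on C3 are one enol ether oxygen, so C14–O–C3=C15–C16 is a β-alkoxyacrylate and C1=C2 is a vinyl group two atoms away, a 1,5-diene for a crossed [2+2] cycloaddition. The macrocycle is therefore closed at a C–O bond as a 13-membered ether and converted into the carbocycle by light and acid.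

## Logic of the disconnections

**23 ⇒ 21.** The C15=C17 double bond is masked as the dimethylamine adduct. The methylene lactone would not survive desilylation and acetylation cleanly, and the amine is inert to both. The forward step must eliminate under conditions that spare two acetates, so quaternisation and bicarbonate are used.

**21 ⇒ 20 ⇒ 19 ⇒ 18.** The two acetyl C–O bonds, the two Si–O bonds and the C15–C17 bond are cut in turn. This leaves a lactone whose only acidic C–H is at C15, so the Mannich reaction needs no regiocontrol. The demand is that C3 is already an alcohol (a ketone would enolise first) and that the C3 alkoxide does not attack the lactone.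

**18 ⇒ 17.** The C3–H bond is removed to give the ketone, which is what the key step delivers. One stereocentre disappears. The forward reduction must be controlled by the reagent, because the facial bias of the macrocycle is unknown and the C4 oxygen is silylated.

**17 ⇒ 14 (key).** C1–C15, C2–C3 and the lactone C16–O bond are cut, and C3 is reconnected to C15 and to the C14 oxygen. The carbocycle and the lactone collapse to a 13-membered cyclic β-alkoxyacrylate with a vinyl group on C14. Two rings and the C1 stereocentre are removed, and the macrocyclisation is moved to a C–O bond. The forward step needs the crossed regiochemistry, the right face at C1, reaction of the vinyl group only, a sensitiser that leaves the other olefins alone, and an acid fragmentation that spares two silyl ethers.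

**14 ⇒ 13.** The enol ether O–C3 bond is cut to a C14 alcohol and an ynoate. This opens the ring to a linear chain. The forward 13-exo-dig oxa-Michael closure must beat oligomerisation and migration of the neighbouring C13 silyl group; its geometry is irrelevant.

**13 ⇒ 12 ⇒ 11 ⇒ 10.** The C14–O–PMB bond, the C15–C16 bond and the two Si–O bonds are cut. C16 is added late so that no step before it has to tolerate an ynoate. The C14 oxygen arrives as a PMB ether and the other two hydroxyls are silylated together. The forward steps need selective acetylide formation and a DDQ cleavage that leaves the allylic system intact.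

**10 ⇒ 6 + 9.** The C13–C14 bond is cut. An anti-alkoxyallylation sets C13, C14 and the vinyl group in one step with the two oxygens already differentiated, which saves an aldol, reduction and olefination sequence. The forward step needs pure E geometry in 9 and high facial control, because C4 is remote and the diastereomers would be hard to separate.

**9 ⇒ 8 ⇒ 7.** The double bond is shifted back and the C–B bond is cut, leading to a propargyl ether. The transposition must give the E enol ether.

**6 ⇒ 4.** The C13 oxygen is removed. The forward allylic oxidation must pick the E-methyl of the terminal olefin over the internal one.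

**4 ⇒ 3 ⇒ 2 ⇒ 1.** The alkyne is traced to an epoxy chloride and the epoxide to farnesol. Farnesol supplies C3–C13, C15 and both E olefins, and asymmetric epoxidation sets the C4 carbinol reliably. The eliminations must not break the C4–O bond.

## Other disconnections considered

**Alternative 1:** The cut is C9–C10, between the two olefin units.

- Forward step: the open-chain bromo sulfone A1, which already holds the lactone, the acetonide and the C13 silyl ether, is deprotonated at C9 with KN(SiMe3)2 at low temperature and high dilution; the anion displaces the allylic bromide at C10 to give A2 as C9 epimers, and the sulfone is removed later.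
- In favour: the new bond is remote from every stereocentre, both olefin geometries are fixed beforehand, and sulfone alkylation is one of the most used closures of 14-membered terpenoid rings.
- Against it here: A1 must contain the trans-lactone and all five stereocentres, so the ring closure contributes nothing to the stereochemical problem. The lactone C15 protons are about as acidic as the allylic sulfone, so enolisation and loss of the C14 oxygen can compete. SN2' attack is possible. Desulfonylation next to an allylic C13 oxygen and a lactone risks double-bond migration.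
- Comparison: on structure, A2 is further from the target than 17, because the sulfone and the acetonide must still be removed. On mechanism, the ionic SN2 closure is better understood than the photochemical step, and Alternative 1 is the better plan on predictability of the ring closure and on safety of the olefin geometry (no sensitiser). On step economy the chosen plan should be shorter, because its key step makes ring, lactone and C1 together.

**Alternative 2:** The cut is C13–C14.

- Forward step: the dialdehyde ester A3 (C13 enal, C14 aldehyde on C1) is coupled with low-valent titanium (TiCl3 with Zn–Cu couple) at high dilution; the pinacol closes the ring and the C14 alkoxide lactonises onto the ester to give A4.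
- In favour: ring and both oxygenated carbons are made at once. The lactonisation differentiates the two new hydroxyls without protecting groups, which is better than the chosen plan, where a PMB ether and a silyl ether are needed. A4 already contains the C3/C4 diol, so no ketone reduction follows; on this point it is also closer to the target than 17.
- Against it here: two stereocentres are formed in the ring closure with no reliable control of anti versus syn or of their sense relative to C1. The enal can couple at its vinylogous position or be deoxygenated. C1 in A3 is α to an aldehyde and can epimerise.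
- Comparison: on mechanism, ketyl coupling on titanium is stereochemically loose, whereas the chosen plan fixes C13 and C14 in an open chain and creates only C1 through a five-membered transition state. On step economy the end is shorter from A4, but the route to A3 must build C1, C3 and C4 acyclically, so the total should be comparable or longer.

**Alternative 3:** The cut is C5–C6.

- Forward step: the 16-membered allyl β-keto ester A5 is ionised by zerovalent palladium (Pd(PPh3)4), loses CO2, and the C5 enolate recombines with the allyl terminus C6 to give A6.
- In favour: the large ring is made by a lactonisation and then contracted. This is the same idea as the chosen plan (close at a heteroatom, then extrude it), and on this concept the two are equal. Conditions are neutral and catalytic, and no light is needed, which is better for scale.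
- Against it here: the enolate and the π-allyl partner can cross over to dimers. Attack at C8 and syn–anti isomerisation of the allyl unit threaten the regiochemistry and the C7=C8 geometry. A6 lacks the C4 methyl group, so a late methyl addition must set a tertiary stereocentre next to an epimerisable C3 and in the presence of a lactone.
- Comparison: on structure, 17 is more advanced than A6, because C4 is complete. On mechanism, each elementary step of Alternative 3 is known and this is arguably a firmer footing than the chosen key step. On step economy it is longer, because both chain ends need separate functionalisation before lactonisation and C4 must be finished afterwards.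

Key step: step 12

## Route

Step 1
Reactants: 1 (2E,6E)-farnesol
Product: 2 (2R,3R)-2,3-epoxyfarnesol
Conditions: Ti(OiPr)4 (10 mol%), D-(−)-diethyl tartrate (12 mol%), t-BuOOH, 4 Å MS, CH2Cl2, −20 °C
Reagents that add atoms: tert-butyl hydroperoxide, CC(C)(C)OO
Why: Sharpless asymmetric epoxidation; the titanium tartrate binds the allylic hydroxyl, so only C2=C3 of farnesol reacts, and D-(−)-tartrate delivers oxygen to the face that gives (2R,3R), which fixes the future C4 carbinol as R.

Step 2
Reactants: 2 (2R,3R)-2,3-epoxyfarnesol
Product: 3 (2S,3R)-epoxy chloride
Conditions: PPh3, CCl4, NaHCO3, reflux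
Reagents that add atoms: tetrachloromethane, ClC(Cl)(Cl)Cl
Why: Appel chlorination of the primary alcohol; the bicarbonate buffer keeps the trisubstituted epoxide closed, and no stereocentre is touched (the descriptor at C2 changes only through the priority of chlorine).

Step 3
Reactants: 3 (2S,3R)-epoxy chloride
Product: 4 (3R,6E)-3,7,11-trimethyldodeca-6,10-dien-1-yn-3-ol
Conditions: n-BuLi (3.3 equiv), THF, −40 → −20 °C; aq. NH4Cl
Reagents that add atoms: none
Why: Base-induced double elimination of a 2,3-epoxy chloride: deprotonation next to chlorine opens the epoxide to a chlorovinyl alkoxide and loss of HCl gives the acetylide; the C–O bond of the carbinol carbon is never broken, so the tertiary propargylic alcohol keeps the R configuration.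

Step 4
Reactants: 4 (3R,6E)-3,7,11-trimethyldodeca-6,10-dien-1-yn-3-ol
Product: 6 (2E,6E,10R)-hydroxy enynal, via allylic alcohol 5 (not isolated)
Conditions: SeO2 (0.3 equiv), t-BuOOH, salicylic acid (cat.), CH2Cl2, 0 °C → rt; filtration; then MnO2, CH2Cl2, rt
Reagents that add atoms: tert-butyl hydroperoxide, CC(C)(C)OO
Why: SeO2-catalysed allylic oxidation (ene reaction, then [2,3]-shift) attacks the E-methyl of the terminal isopropylidene, the more accessible of the two trisubstituted olefins, and gives the E allylic alcohol; MnO2 then oxidises only this primary allylic alcohol, so the crude alcohol/aldehyde mixture converges on the enal.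

Step 5
Reactants: 7 4-methoxybenzyl propargyl ether
Product: 8 (E)-3-(4-methoxybenzyloxy)prop-1-enyl pinacolboronate
Conditions: pinacolborane (1.1 equiv), Cp2Zr(H)Cl (5 mol%), Et3N (10 mol%), neat, 60 °C
Reagents that add atoms: pinacolborane, [H]B1OC(C)(C)C(C)(C)O1
Why: Zirconium-catalysed syn hydroboration of a terminal alkyne places boron on the terminal carbon and gives the E alkenylboronate.

Step 6
Reactants: 8 (E)-3-(4-methoxybenzyloxy)prop-1-enyl pinacolboronate
Product: 9 (E)-3-(4-methoxybenzyloxy)allyl pinacolboronate
Conditions: [Ir(cod)(PMePh2)2]PF6 (2 mol%, activated with H2), THF, rt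
Reagents that add atoms: none
Why: Iridium hydride catalysed 1,3-hydrogen shift, the known isomerisation of allyl ethers to (E)-propenyl ethers; conjugation with oxygen drives the double bond out of conjugation with boron and gives the γ-alkoxyallyl boronate with E geometry.

Step 7
Reactants: 6 (2E,6E,10R)-hydroxy enynal; 9 (E)-3-(4-methoxybenzyloxy)allyl pinacolboronate
Product: 10 (3R,12S,13R)-anti-diol mono-PMB ether
Conditions: (R)-3,3'-bis(2,4,6-triisopropylphenyl)-1,1'-binaphthyl-2,2'-diyl hydrogen phosphate ((R)-TRIP, 5 mol%), 4 Å MS, toluene, −30 °C → rt; aq. NaHCO3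
Reagents that add atoms: none
Why: Chiral phosphoric acid catalysed allylboration through a closed chair transition state; the E γ-alkoxy group sits equatorial and gives the anti relation of the C13 hydroxyl and the C14 ether, while the acid, bound to a boronate oxygen and the formyl hydrogen, exposes the Re face of the enal and sets 13S and hence 14R. The boronate reacts only with the aldehyde, so the alkyne and the tertiary alcohol are spectators.

Step 8
Reactants: 10 (3R,12S,13R)-anti-diol mono-PMB ether
Product: 11 bis-TBS ether
Conditions: TBSOTf (3 equiv), 2,6-lutidine, CH2Cl2, −78 → 0 °C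
Reagents that add atoms: tert-butyldimethylsilyl trifluoromethanesulfonate, CC(C)(C)[Si](C)(C)OS(=O)(=O)C(F)(F)F
Why: The silyl triflate is reactive enough to silylate the secondary C13 and the tertiary C4 hydroxyl in one operation; the hindered base does not add to anything and the PMB ether is stable.

Step 9
Reactants: 11 bis-TBS ether
Product: 12 methyl ynoate
Conditions: n-BuLi (1.1 equiv), THF, −78 °C; ClCO2Me, −78 → −20 °C
Reagents that add atoms: methyl chloroformate, COC(=O)Cl
Why: Deprotonation of the terminal alkyne is far faster than any other metalation in 11, and the acetylide is acylated by the chloroformate to install C16.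

Step 10
Reactants: 12 methyl ynoate
Product: 13 C14 alcohol
Conditions: DDQ, CH2Cl2/pH 7 buffer, 0 °C
Reagents that add atoms: none
Why: Oxidative cleavage of the PMB ether by hydride abstraction from the electron-rich benzylic position; buffered and cold conditions spare the silyl ethers, the ynoate and the allylic C14–H.

Step 11
Reactants: 13 C14 alcohol
Product: 14 13-membered cyclic β-alkoxyacrylate
Conditions: LiN(SiMe3)2 (0.3 equiv), THF, 1 mM (slow addition of 13), −40 → 0 °C; AcOH
Reagents that add atoms: none
Why: Base-catalysed oxa-Michael addition (13-exo-dig) of the C14 alkoxide to C3 of the ynoate, which cannot isomerise because C4 is quaternary; the resulting allenolate is protonated by the next molecule of 13, so the base is catalytic. The lithium counter-ion and low temperature are chosen to keep the neighbouring C13 silyl group from migrating, and either enol ether geometry is acceptable.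

Step 12
Reactants: 14 13-membered cyclic β-alkoxyacrylate
Product: 17 macrocyclic keto γ-lactone, via oxabicyclohexane photoadduct 15 (not isolated), via hydroxy keto ester 16 (not isolated)
Conditions: hν (300–350 nm, Pyrex), PhCOMe (0.1 M), MeCN (5 mM), Ar, 20 °C; then H2O (50 equiv), (±)-camphorsulfonic acid (1 equiv), 20 → 40 °C
Reagents that add atoms: water, O
Why: Proposed new method: triplet energy transfer from acetophenone (about 74 kcal/mol, below the roughly 78 kcal/mol of the two isolated trisubstituted olefins, so their E geometry should survive, which acetone would not allow) populates the push–pull alkoxyacrylate, whose C15 terminus adds 5-exo-trig to the internal vinyl carbon C1 (rule of five), and after intersystem crossing the C2/C3 biradical recombines to the crossed cyclobutane, the 2-oxabicyclo[2.1.1]hexane 15. The closest known chemistry is the sensitised crossed [2+2] cycloaddition of acyclic allyl 3-oxyacrylates to 2-oxabicyclo[2.1.1]hexanes and, for the second stage, the De Mayo cycloaddition/retro-aldol sequence and the acid-induced opening of 2-alkoxycyclobutane esters; neither has been run inside a macrocycle or combined in one flask. In 15 the C3–C15 bond lies antiperiplanar to a lone pair of the ring oxygen and carries the ester at its other end, so protonation of the ester lets this strained donor–acceptor bond break to a five-membered oxocarbenium ion and an ester enol; water turns the ion into the C3 ketone and the free C14 hydroxyl (16), which lactonises onto C16 with loss of methanol. Ring closures: the transient oxolane by 5-exo-trig radical addition, the cyclobutane by biradical recombination, the 14-membered carbocycle by net insertion of C1–C2 in place of the ring oxygen (no entropically costly macrocyclisation occurs here), and the γ-lactone by 5-exo-trig acyl substitution. The only new stereocentre, C1, is set in the first bond formation: in the chair-like transition state the C13 chain on C14 is pseudo-equatorial and trans to the exocyclic C2, which places C13 on the C15 side of the bicycle and therefore trans to C2 on the lactone (1R). Selectivity for the vinyl group over C11=C12 rests on the five-membered first closure being open only to the vinyl group (C11=C12 would need a six- or seven-membered closure onto a hindered ring olefin), and the crossed regiochemistry on the two-atom tether. Excess water and a Brønsted acid are chosen so that hydration of the oxocarbenium ion outruns capture by C7=C8, and both TBS ethers should survive.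

Step 13
Reactants: 17 macrocyclic keto γ-lactone
Product: 18 (3S)-hydroxy lactone
Conditions: (R)-1-methyl-3,3-diphenyltetrahydro-1H,3H-pyrrolo[1,2-c][1,3,2]oxazaborole ((R)-Me-CBS, 1 equiv), catecholborane (2 equiv), toluene, −78 → −30 °C
Reagents that add atoms: none
Why: Corey–Bakshi–Shibata reduction; the ketone lies between the fully substituted C4 (large) and the C2 methylene (small), so the oxazaborolidine binds the carbonyl lone pair anti to C4 and the (R)-catalyst delivers hydride to the face that gives 3S, anti to the C4 oxygen. Catecholborane does not hydroborate the trisubstituted olefins or reduce the lactone at this temperature.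

Step 14
Reactants: 18 (3S)-hydroxy lactone
Product: 19 α-(dimethylaminomethyl) lactone
Conditions: LiN(iPr)2 (2.5 equiv), THF, −78 °C; Me2N=CH2 iodide (3 equiv), −78 → 0 °C
Reagents that add atoms: N,N-dimethylmethyleneiminium iodide (Eschenmoser's salt), C=[N+](C)C.[I-]
Why: Mannich alkylation of the lactone enolate; the first equivalent of base takes the C3 hydroxyl proton, the lactone is the only enolisable carbonyl, and the configuration of the new C15 centre is irrelevant because it becomes sp2. The amine is a masked methylene that tolerates the next two steps.

Step 15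
Reactants: 19 α-(dimethylaminomethyl) lactone
Product: 20 amino triol
Conditions: aq. HF (48%), MeCN, 0 °C → rt
Reagents that add atoms: none
Why: Fluoride-driven cleavage of both TBS ethers, including the hindered tertiary one; the amine is protonated and protected, and the lactone, the tertiary alcohol and the olefins tolerate the medium.

Step 16
Reactants: 20 amino triol
Product: 21 amino diacetate
Conditions: Ac2O (3 equiv), pyridine, DMAP (cat.), CH2Cl2, 0 °C → rt
Reagents that add atoms: acetic anhydride, CC(=O)OC(C)=O
Why: Acetylation of the two secondary hydroxyls at C3 and C13; the tertiary C4 hydroxyl is too hindered to react under these conditions and the tertiary amine cannot be acylated.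

Step 17
Reactants: 21 amino diacetate
Product: 23 crassocolide B, via trimethylammonium iodide 22 (not isolated)
Conditions: MeI, CH2Cl2, rt; then aq. NaHCO3, EtOAc, rt
Reagents that add atoms: none
Why: Quaternisation of the amine and E1cB loss of trimethylamine from the β-ammonium lactone reveal the exocyclic methylene in the last step; bicarbonate is too mild to cleave the acetates or to epimerise C1.

## Compound list

1 | (2E,6E)-farnesol | OC/C=C(\C)CC/C=C(\C)CCC=C(C)C | starting material
2 | (2R,3R)-2,3-epoxyfarnesol, [(2R,3R)-3-[(3E)-4,8-dimethylnona-3,7-dien-1-yl]-3-methyloxiran-2-yl]methanol | OC[C@H]1O[C@]1(C)CC/C=C(\C)CCC=C(C)C | intermediate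
3 | (2S,3R)-2-(chloromethyl)-3-[(3E)-4,8-dimethylnona-3,7-dien-1-yl]-3-methyloxirane | ClC[C@H]1O[C@]1(C)CC/C=C(\C)CCC=C(C)C | intermediate
4 | (3R,6E)-3,7,11-trimethyldodeca-6,10-dien-1-yn-3-ol | C#C[C@](C)(O)CC/C=C(\C)CCC=C(C)C | intermediate
5 | (2E,6E,10R)-2,6,10-trimethyldodeca-2,6-dien-11-yne-1,10-diol | C#C[C@](C)(O)CC/C=C(\C)CC/C=C(\C)CO | intermediate (not isolated)
6 | (2E,6E,10R)-10-hydroxy-2,6,10-trimethyldodeca-2,6-dien-11-ynal | C#C[C@](C)(O)CC/C=C(\C)CC/C=C(\C)C=O | intermediate
7 | 4-methoxybenzyl propargyl ether, 1-methoxy-4-[(prop-2-yn-1-yloxy)methyl]benzene | C#CCOCc1ccc(OC)cc1 | starting material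
8 | 2-[(E)-3-(4-methoxybenzyloxy)prop-1-en-1-yl]-4,4,5,5-tetramethyl-1,3,2-dioxaborolane | COc1ccc(COC/C=C/B2OC(C)(C)C(C)(C)O2)cc1 | intermediate
9 | 2-[(E)-3-(4-methoxybenzyloxy)prop-2-en-1-yl]-4,4,5,5-tetramethyl-1,3,2-dioxaborolane | COc1ccc(CO/C=C/CB2OC(C)(C)C(C)(C)O2)cc1 | intermediate
10 | (3R,6E,10E,12S,13R)-13-(4-methoxybenzyloxy)-3,7,11-trimethylpentadeca-6,10,14-trien-1-yne-3,12-diol (target C4, C13, C14 = chain C3, C12, C13) | C#C[C@](C)(O)CC/C=C(\C)CC/C=C(\C)[C@H](O)[C@H](OCc1ccc(OC)cc1)C=C | intermediate
11 | (3R,6E,10E,12S,13R)-3,12-bis(tert-butyldimethylsilyloxy)-13-(4-methoxybenzyloxy)-3,7,11-trimethylpentadeca-6,10,14-trien-1-yne | C#C[C@](C)(O[Si](C)(C)C(C)(C)C)CC/C=C(\C)CC/C=C(\C)[C@H](O[Si](C)(C)C(C)(C)C)[C@H](OCc1ccc(OC)cc1)C=C | intermediate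
12 | methyl (4R,7E,11E,13S,14R)-4,13-bis(tert-butyldimethylsilyloxy)-14-(4-methoxybenzyloxy)-4,8,12-trimethylhexadeca-7,11,15-trien-2-ynoate | COC(=O)C#C[C@](C)(O[Si](C)(C)C(C)(C)C)CC/C=C(\C)CC/C=C(\C)[C@H](O[Si](C)(C)C(C)(C)C)[C@H](OCc1ccc(OC)cc1)C=C | intermediate
13 | methyl (4R,7E,11E,13S,14R)-4,13-bis(tert-butyldimethylsilyloxy)-14-hydroxy-4,8,12-trimethylhexadeca-7,11,15-trien-2-ynoate | COC(=O)C#C[C@](C)(O[Si](C)(C)C(C)(C)C)CC/C=C(\C)CC/C=C(\C)[C@H](O[Si](C)(C)C(C)(C)C)[C@H](O)C=C | intermediate
14 | methyl (2E)-2-[(3R,6E,10E,12S,13R)-3,12-bis(tert-butyldimethylsilyloxy)-13-ethenyl-3,7,11-trimethyl-1-oxacyclotrideca-6,10-dien-2-ylidene]acetate (13-membered cyclic β-alkoxyacrylate; ring atoms 2, 3, 12, 13 = target C3, C4, C13, C14) | C=C[C@H]1O/C(=C/C(=O)OC)[C@](C)(O[Si](C)(C)C(C)(C)C)CC/C=C(\C)CC/C=C(\C)[C@@H]1O[Si](C)(C)C(C)(C)C | intermediate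
15 | crossed photoadduct: 2-oxabicyclo[2.1.1]hexane with bridgeheads C3 (bearing C4) and C1, bridges O–C14, C15 (methyl ester, configuration open) and C2; C13 on the C15 side; both TBS ethers and both E olefins retained | COC(=O)C1[C@@]23O[C@H]([C@@H]1C2)[C@@H](O[Si](C)(C)C(C)(C)C)/C(C)=C/CC/C(C)=C/CC[C@@]3(C)O[Si](C)(C)C(C)(C)C | intermediate (not isolated)
16 | methyl 2-[(1R,4R,13S,14R,7E,11E)-4,13-bis(tert-butyldimethylsilyloxy)-14-hydroxy-4,8,12-trimethyl-3-oxocyclotetradeca-7,11-dien-1-yl]acetate (target locants) | COC(=O)C[C@H]1CC(=O)[C@](C)(O[Si](C)(C)C(C)(C)C)CC/C=C(\C)CC/C=C(\C)[C@H](O[Si](C)(C)C(C)(C)C)[C@@H]1O | intermediate (not isolated)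
17 | keto γ-lactone: 14-membered carbocycle with C3 ketone, C4 (R) methyl and OTBS, C13 (S) OTBS, 7E,11E olefins, trans-fused lactone C14(R)–O–C16(=O)–C15H2–C1(R) | C1C(=O)O[C@@H]2[C@@H]1CC(=O)[C@](C)(O[Si](C)(C)C(C)(C)C)CC/C=C(\C)CC/C=C(\C)[C@@H]2O[Si](C)(C)C(C)(C)C | intermediate
18 | (1R,3S,4R,13S,14R)-3-hydroxy analogue of 17 (C3 alcohol, C4 and C13 OTBS) | C1C(=O)O[C@@H]2[C@@H]1C[C@H](O)[C@](C)(O[Si](C)(C)C(C)(C)C)CC/C=C(\C)CC/C=C(\C)[C@@H]2O[Si](C)(C)C(C)(C)C | intermediate
19 | 18 bearing CH2NMe2 on C15 (C15 epimers) | CN(C)CC1C(=O)O[C@@H]2[C@@H]1C[C@H](O)[C@](C)(O[Si](C)(C)C(C)(C)C)CC/C=C(\C)CC/C=C(\C)[C@@H]2O[Si](C)(C)C(C)(C)C | intermediate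
20 | amino triol: C15-(dimethylaminomethyl) lactone with free hydroxyls at C3, C4 and C13 | CN(C)CC1C(=O)O[C@@H]2[C@@H]1C[C@H](O)[C@](C)(O)CC/C=C(\C)CC/C=C(\C)[C@@H]2O | intermediate
21 | amino diacetate: 20 with acetates at C3 and C13, C4 hydroxyl free | CN(C)CC1C(=O)O[C@@H]2[C@@H]1C[C@H](OC(C)=O)[C@](C)(O)CC/C=C(\C)CC/C=C(\C)[C@@H]2OC(C)=O | intermediate
22 | trimethylammonium iodide of 21 | C[N+](C)(C)CC1C(=O)O[C@@H]2[C@@H]1C[C@H](OC(C)=O)[C@](C)(O)CC/C=C(\C)CC/C=C(\C)[C@@H]2OC(C)=O.[I-] | intermediate (not isolated)
23 | crassocolide B | C=C1C(=O)O[C@@H]2[C@@H]1C[C@H](OC(C)=O)[C@](C)(O)CC/C=C(\C)CC/C=C(\C)[C@@H]2OC(C)=O | target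

## Step count and weakest steps

Total: 17 steps. Longest linear sequence: 15 steps (1 to 23 through steps 1–4 and 7–17); steps 5 and 6 make the allylboronate 9.

**Step 12 (key step).** The most likely failure is unselective photochemistry:
- a boat-like first closure that gives the cis-lactone epimer at C1;
- loss of E geometry in the ring olefins by partial energy transfer;
- hydrogen abstraction or oxetane formation by the ketone triplet;
- after irradiation, a photoadduct whose single ester is too weak an acceptor for clean fragmentation, so that stronger acid strips silyl groups or the oxocarbenium ion is trapped by C7=C8.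

The fallback uses only known reaction types and closes the ring at C1–C2 by conjugate addition. It sets out from 13. Acylation with acryloyl chloride and iPr2NEt gives the acrylate F1. Ring-closing metathesis with the second-generation Hoveyda–Grubbs catalyst (the hindered, electron-poor ynoate should be a poor partner) gives the butenolide F2. Gold-catalysed hydration of the ynoate ((Ph3P)AuNTf2, wet dioxane) gives the β-keto ester F3. Cs2CO3 in MeCN at high dilution adds the C2 carbanion to C1 of the butenolide, anti to the C13-bearing substituent, to give the macrocyclic β-keto ester F4. Krapcho dealkoxycarbonylation (LiCl, wet DMSO, 130 °C) returns the route at 17.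

**Step 11.** The most likely failure is 1,2-migration of the C13 silyl group to the C14 alkoxide followed by closure of the 12-membered isomer, together with oligomerisation and slow attack at the hindered C3. The fallback avoids any alkoxide. It sets out from 12. Catalytic NaOMe in MeOH adds methanol to the ynoate to give the β-methoxyacrylate F5. DDQ frees the C14 hydroxyl to give F6. Acid-catalysed exchange of the enol ether (camphorsulfonic acid, toluene, 5 Å MS, high dilution, 50 °C, below the temperature of a Claisen shift) closes the ring with loss of methanol and comes back at 14.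

**Step 7 (and the preparation of 9 in step 6).** The most likely failure is insufficient facial control on a hindered 2-methyl enal, or erosion of the E geometry of 9; either gives a C13/C14 diastereomer that the remote C4 centre makes hard to remove. The fallback swaps catalyst control for a stoichiometric chiral borane and an inversion. It sets out from 7 and 6. Semihydrogenation of 7 (H2, Pd/CaCO3 poisoned with Pb(OAc)2, quinoline) gives allyl 4-methoxybenzyl ether F7. Metalation with sec-BuLi, then (−)-B-methoxydiisopinocampheylborane and BF3·OEt2, gives the (Z)-γ-alkoxyallylborane F8. F8 adds to 6 on the Si face to give the syn adduct F9 (13R,14R). Mitsunobu reaction with 4-nitrobenzoic acid inverts C13 to give the ester F10. K2CO3 in MeOH returns the route at 10.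

**Step 13.** The most likely failure is a mismatch between the catalyst and the conformational bias of the macrocycle (poor facial selectivity), or a reduction so slow that a more reactive borane and hence hydroboration would be needed. The fallback uses substrate control through a chelate. It sets out from 17. Aqueous HF in MeCN removes both silyl groups to give the keto diol F11. Zn(BH4)2 in Et2O at −20 °C reduces the chelated α-hydroxy ketone from the methyl face, which is also the outer face of the ring, to give the 3,4-anti triol F12. TESOTf and 2,6-lutidine give the tris-TES ether F13. LiN(iPr)2 and Eschenmoser's salt give the amine F14. HF·pyridine returns the route at 20.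

**Step 4.** The most likely failure is attack at the wrong allylic position (the internal olefin or the Z-methyl), over-oxidation and low conversion. The fallback rebuilds the enal instead of oxidising a C–H bond. It sets out from 4. NBS in aqueous THF forms the terminal bromohydrin F15. K2CO3 in MeOH gives the epoxide F16. HIO4 cleaves it to the aldehyde F17. Wittig reaction with Ph3P=C(CH3)CHO gives the E enal and comes back at 6.

## Further compounds

F1 | step 12 | acrylate of 13 at the C14 oxygen | COC(=O)C#C[C@](C)(O[Si](C)(C)C(C)(C)C)CC/C=C(\C)CC/C=C(\C)[C@H](O[Si](C)(C)C(C)(C)C)[C@H](OC(=O)C=C)C=C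
F2 | step 12 | butenolide (C1=C15) carrying the silylated ynoate chain | COC(=O)C#C[C@](C)(O[Si](C)(C)C(C)(C)C)CC/C=C(\C)CC/C=C(\C)[C@H](O[Si](C)(C)C(C)(C)C)[C@@H]1OC(=O)C=C1
F3 | step 12 | β-keto ester butenolide (C3 ketone) | COC(=O)CC(=O)[C@](C)(O[Si](C)(C)C(C)(C)C)CC/C=C(\C)CC/C=C(\C)[C@H](O[Si](C)(C)C(C)(C)C)[C@@H]1OC(=O)C=C1
F4 | step 12 | 17 bearing a methoxycarbonyl group on C2 (C2 epimers) | C1C(=O)O[C@@H]2[C@@H]1C(C(=O)OC)C(=O)[C@](C)(O[Si](C)(C)C(C)(C)C)CC/C=C(\C)CC/C=C(\C)[C@@H]2O[Si](C)(C)C(C)(C)C
F5 | step 11 | β-methoxyacrylate from 12 (geometry open) | COC(=O)C=C(OC)[C@](C)(O[Si](C)(C)C(C)(C)C)CC/C=C(\C)CC/C=C(\C)[C@H](O[Si](C)(C)C(C)(C)C)[C@H](OCc1ccc(OC)cc1)C=C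
F6 | step 11 | β-methoxyacrylate with free C14 hydroxyl | COC(=O)C=C(OC)[C@](C)(O[Si](C)(C)C(C)(C)C)CC/C=C(\C)CC/C=C(\C)[C@H](O[Si](C)(C)C(C)(C)C)[C@H](O)C=C
F7 | step 7 | allyl 4-methoxybenzyl ether | C=CCOCc1ccc(OC)cc1
F8 | step 7 | (Z)-3-(4-methoxybenzyloxy)allyl-diisopinocampheylborane, isopinocampheyl groups from (+)-α-pinene | COc1ccc(CO/C=C\CB([C@@H]2C[C@@H]3C[C@H]([C@H]2C)C3(C)C)[C@@H]2C[C@@H]3C[C@H]([C@H]2C)C3(C)C)cc1
F9 | step 7 | syn adduct, C13 epimer of 10 (13R,14R in target locants) | C#C[C@](C)(O)CC/C=C(\C)CC/C=C(\C)[C@@H](O)[C@H](OCc1ccc(OC)cc1)C=C
F10 | step 7 | 4-nitrobenzoate of 10 at the C13 oxygen (13S) | C#C[C@](C)(O)CC/C=C(\C)CC/C=C(\C)[C@H](OC(=O)c1ccc(cc1)[N+](=O)[O-])[C@H](OCc1ccc(OC)cc1)C=C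
F11 | step 13 | keto diol, 17 without silyl groups | C1C(=O)O[C@@H]2[C@@H]1CC(=O)[C@](C)(O)CC/C=C(\C)CC/C=C(\C)[C@@H]2O
F12 | step 13 | (3S,4R)-triol lactone | C1C(=O)O[C@@H]2[C@@H]1C[C@H](O)[C@](C)(O)CC/C=C(\C)CC/C=C(\C)[C@@H]2O
F13 | step 13 | tris(triethylsilyl) ether of F12 | C1C(=O)O[C@@H]2[C@@H]1C[C@H](O[Si](CC)(CC)CC)[C@](C)(O[Si](CC)(CC)CC)CC/C=C(\C)CC/C=C(\C)[C@@H]2O[Si](CC)(CC)CC
F14 | step 13 | F13 bearing CH2NMe2 on C15 | CN(C)CC1C(=O)O[C@@H]2[C@@H]1C[C@H](O[Si](CC)(CC)CC)[C@](C)(O[Si](CC)(CC)CC)CC/C=C(\C)CC/C=C(\C)[C@@H]2O[Si](CC)(CC)CC
F15 | step 4 | terminal bromohydrin of 4 (10-bromo-11-hydroxy, C10 epimers) | C#C[C@](C)(O)CC/C=C(\C)CCC(Br)C(C)(C)O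
F16 | step 4 | terminal 10,11-epoxide of 4 | C#C[C@](C)(O)CC/C=C(\C)CCC1OC1(C)C
F17 | step 4 | (4E,8R)-8-hydroxy-4,8-dimethyldec-4-en-9-ynal | C#C[C@](C)(O)CC/C=C(\C)CCC=O
A1 | alternative 1 | open-chain C10 allylic bromide with C9 phenyl sulfone, lactone, acetonide and C13 OTBS in place | BrC/C=C(\C)[C@H](O[Si](C)(C)C(C)(C)C)[C@@H]1OC(=O)C[C@H]1C[C@@H]2OC(C)(C)O[C@]2(C)CC/C=C(\C)CS(=O)(=O)c1ccccc1
A2 | alternative 1 | macrocyclic γ-lactone with C9 sulfone (C9 epimers) | C1C(=O)O[C@@H]2[C@@H]1C[C@@H]3OC(C)(C)O[C@]3(C)CC/C=C(\C)C(S(=O)(=O)c4ccccc4)C/C=C(\C)[C@@H]2O[Si](C)(C)C(C)(C)C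
A3 | alternative 2 | dialdehyde methyl ester: C13 enal, C14 aldehyde, acetonide at C3/C4 | O=C/C(C)=C/CC/C(C)=C/CC[C@@]1(C)OC(C)(C)O[C@H]1C[C@H](CC(=O)OC)C=O
A4 | alternative 2 | macrocyclic C13-hydroxy γ-lactone with acetonide | C1C(=O)O[C@@H]2[C@@H]1C[C@@H]3OC(C)(C)O[C@]3(C)CC/C=C(\C)CC/C=C(\C)[C@@H]2O
A5 | alternative 3 | 16-membered allyl β-keto ester (C5 carboxylate to C6 oxygen) fused to the γ-lactone | C1C(=O)O[C@@H]2[C@@H]1C[C@H](OCc3ccc(OC)cc3)C(=O)CC(=O)OC/C=C(\C)CC/C=C(\C)[C@@H]2O[Si](C)(C)C(C)(C)C
A6 | alternative 3 | 14-membered C4 ketone fused to the γ-lactone | C1C(=O)O[C@@H]2[C@@H]1C[C@H](OCc3ccc(OC)cc3)C(=O)CC/C=C(\C)CC/C=C(\C)[C@@H]2O[Si](C)(C)C(C)(C)C
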